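Ring A is an acylphloroglucinol, and its alternating oxygen pattern allows it to be cut into two three-carbon pieces. In chroman numbering, C4a–C5–C6 is the γ-carbon/carbonyl/central-carbon segment of a 1,3-diketone, and C7–C8–C8a is the backbone of malonic acid. The route rests on disconnecting C4a–C8a and C6–C7. In the forward direction, the bis(silyl enol ether) of an open-chain (E)-styryl diketone, made from sulcatone and a chroman cinnamate, is C-acylated twice by malonyl dichloride. This one operation creates the benzene ring with all three oxygens, the prenyl group and the cinnamoyl chain correctly placed. Acid-induced pyran closure and alkaline hydrogenation finish the synthesis.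

Key step: step 4

Remark: the target SMILES contains no stereocentre and no stereogenic double bond, so the compound is achiral and nothing has to be set or resolved. The only stereo-element in the route, the E-alkene made in step 2, is erased in step 6.

Step 1
Reactants: 1 4-bromophenol; 2 isoprene
Product: 4 6-bromo-2,2-dimethylchroman, via ortho-prenylphenol 3 (not isolated)
Conditions: AgOTf (5 mol %), ClCH2CH2Cl, rt
Reagents that add atoms: none
Why: This is the known one-pot phenol–diene chroman synthesis, in which Friedel–Crafts prenylation can only occur ortho because bromine blocks the para position, and the resulting ortho-prenylphenol closes by Markovnikov intramolecular hydroalkoxylation.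

Step 2
Reactants: 4 6-bromo-2,2-dimethylchroman; 5 methyl acrylate
Product: 6 methyl (E)-3-(2,2-dimethylchroman-6-yl)prop-2-enoate
Conditions: Pd(OAc)2 (2 mol %), P(o-tol)3 (8 mol %), Et3N, DMF, 100 °C
Reagents that add atoms: none
Why: The Mizoroki–Heck reaction of an aryl bromide with an acrylate tolerates the chroman ether and should give the E-cinnamate through syn insertion and syn β-hydride elimination.

Step 3
Reactants: 7 6-methylhept-5-en-2-one; 6 methyl (E)-3-(2,2-dimethylchroman-6-yl)prop-2-enoate
Product: 9 (E)-1-(2,2-dimethylchroman-6-yl)-9-methyldeca-1,8-diene-3,5-dione, via lithium enolate 8 (not isolated)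
Conditions: 7 (1.1 equiv), LiHMDS (2.3 equiv), THF, −78 °C; then 6, −78 °C → rt; sat. aq NH4Cl
Reagents that add atoms: LiHMDS, [Li]N([Si](C)(C)C)[Si](C)(C)C (supplies only the lithium of 8; nothing of it remains in 9)
Why: In this crossed Claisen condensation the hindered amide removes a methyl proton under kinetic control, the ester has no enolisable hydrogen and cannot self-condense, and the surplus base turns the product at once into its stabilised diketonate, which drives the acylation and keeps free ketone from scrambling the enolate.

Step 4
Reactants: 9 (E)-1-(2,2-dimethylchroman-6-yl)-9-methyldeca-1,8-diene-3,5-dione; 10 malonyl dichloride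
Product: 13 (E)-1-[2,4,6-trihydroxy-3-(3-methylbut-2-enyl)phenyl]-3-(2,2-dimethylchroman-6-yl)prop-2-en-1-one, via bis(silyloxy)tetraene 11 (not isolated), via acid chloride 12 (not isolated)
Conditions: (i) TMSOTf (2.3 equiv), Et3N (2.6 equiv), Et2O, 0 °C → rt, ether layer decanted from the ammonium salt and concentrated under argon; (ii) 10 (1.05 equiv, freshly distilled), CH2Cl2 (0.02 M), −78 → 0 °C, volatiles removed; (iii) NaOMe, MeOH, argon, 0 °C → rt; 1 M HCl to pH 3–4
Reagents that add atoms: TMSOTf, C[Si](C)(C)OS(=O)(=O)C(F)(F)F (supplies the silyl groups of 11 and 12; none remains in 13)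
Why: Proposed new method: double silylation converts 9 into the electron-rich diene unit of 11, whose terminal γ-carbon, the most nucleophilic site, attacks one acid chloride of 10 with loss of Me3SiCl to form C4a–C8a and give 12; the remaining silyl enol ether then attacks the second acid chloride through the central carbon to form C6–C7, and the acylcyclohexanetrione so formed enolises irreversibly to the arene 13. The closest known reactions are the Effenberger cyclisation (α,α'-double C-acylation of ketone enol ethers by malonyl dichloride) and the formal [3+3] cyclisations of 1,3-bis(silyloxy)dienes with 1,3-dielectrophiles, but joining a diketone-derived diene to malonyl dichloride to make an acylphloroglucinol has not been shown. Ring A closes in a 6-(enolexo)-exo-trig mode, and no stereocentre results because the transient sp3 carbon of 12 becomes aromatic. The step needs the correct γ-carbon and C- rather than O-acylation: the first is secured because the styryl side carries only vinylic hydrogens, so the diene can form only towards the prenyl-bearing CH2, and the second is favoured by the soft silyl enol ether nucleophile, low temperature, high dilution and removal of the amine salts, which would otherwise turn 10 into ketenes. If closure goes through the C5 enol oxygen, the product is a hydroxypyrone lactone, which the closing methoxide treatment opens to a methyl triketo ester that undergoes Claisen cyclisation at the same central carbon, so both channels should converge on 13. No Lewis acid is added in stage (ii), which protects the prenyl alkene and the styryl enone.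

Step 5
Reactants: 13 (E)-1-[2,4,6-trihydroxy-3-(3-methylbut-2-enyl)phenyl]-3-(2,2-dimethylchroman-6-yl)prop-2-en-1-one
Product: 14 (E)-1-(5,7-dihydroxy-2,2-dimethylchroman-6-yl)-3-(2,2-dimethylchroman-6-yl)prop-2-en-1-one
Conditions: p-TsOH·H2O (20 mol %), toluene, 60 °C; crude material carried on
Reagents that add atoms: none
Why: Brønsted-acid intramolecular hydroalkoxylation (Markovnikov protonation to the tertiary cation, six-membered closure) is the standard prenylphenol-to-chroman cyclisation, the free 4'-hydroxyl should be favoured over the 2'-hydroxyl that is hydrogen-bonded to the ketone, and any reversible oxa-Michael closure to flavanone isomers is harmless because these keep the same skeleton and are reopened in step 6.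

Step 6
Reactants: 14 (E)-1-(5,7-dihydroxy-2,2-dimethylchroman-6-yl)-3-(2,2-dimethylchroman-6-yl)prop-2-en-1-one
Product: 15 1-(5,7-dihydroxy-2,2-dimethylchroman-6-yl)-3-(2,2-dimethylchroman-6-yl)propan-1-one
Conditions: H2 (1 atm), 10% Pd/C, 2 M aq KOH/EtOH, rt; then 2 M HCl, 0 °C
Reagents that add atoms: none
Why: Catalytic hydrogenation in aqueous alkali is the established chalcone/flavanone-to-dihydrochalcone process, in which base holds the material as the open chalcone phenolate (E1cB opening of any flavanone), Pd/C saturates the only remaining C=C, and the vinylogous-carboxylate ketone and both aryl ethers are left untouched.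

Compound list
1 | 4-bromophenol | Oc1ccc(Br)cc1 | starting material
2 | isoprene | C=CC(C)=C | starting material
3 | 4-bromo-2-(3-methylbut-2-enyl)phenol | CC(C)=CCc1cc(Br)ccc1O | intermediate (not isolated)
4 | 6-bromo-2,2-dimethylchroman | CC1(C)CCc2cc(Br)ccc2O1 | intermediate
5 | methyl acrylate | C=CC(=O)OC | starting material
6 | methyl (E)-3-(2,2-dimethylchroman-6-yl)prop-2-enoate | COC(=O)/C=C/c1ccc2OC(C)(C)CCc2c1 | intermediate
7 | 6-methylhept-5-en-2-one (sulcatone) | CC(=O)CCC=C(C)C | starting material
8 | lithium 6-methylhepta-1,5-dien-2-olate | [Li+].[O-]C(=C)CCC=C(C)C | intermediate (not isolated)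
9 | (E)-1-(2,2-dimethylchroman-6-yl)-9-methyldeca-1,8-diene-3,5-dione (drawn as the diketo tautomer) | CC(C)=CCCC(=O)CC(=O)/C=C/c1ccc2OC(C)(C)CCc2c1 | intermediate
10 | malonyl dichloride | O=C(Cl)CC(=O)Cl | starting material
11 | (1E)-1-(2,2-dimethylchroman-6-yl)-9-methyl-3,5-bis(trimethylsilyloxy)deca-1,3,5,8-tetraene (enol ether geometry not defined and irrelevant) | CC(C)=CCC=C(O[Si](C)(C)C)C=C(O[Si](C)(C)C)/C=C/c1ccc2OC(C)(C)CCc2c1 | intermediate (not isolated)
12 | (8E)-9-(2,2-dimethylchroman-6-yl)-4-(3-methylbut-2-enyl)-3,5-dioxo-7-(trimethylsilyloxy)nona-6,8-dienoyl chloride (racemic at C4; centre lost on aromatisation) | CC(C)=CCC(C(=O)CC(=O)Cl)C(=O)C=C(O[Si](C)(C)C)/C=C/c1ccc2OC(C)(C)CCc2c1 | intermediate (not isolated)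
13 | (E)-1-[2,4,6-trihydroxy-3-(3-methylbut-2-enyl)phenyl]-3-(2,2-dimethylchroman-6-yl)prop-2-en-1-one (3'-prenyl-2',4',6'-trihydroxychalcone) | CC(C)=CCc1c(O)cc(O)c(C(=O)/C=C/c2ccc3OC(C)(C)CCc3c2)c1O | intermediate
14 | (E)-1-(5,7-dihydroxy-2,2-dimethylchroman-6-yl)-3-(2,2-dimethylchroman-6-yl)prop-2-en-1-one | CC1(C)CCc2c(O)c(C(=O)/C=C/c3ccc4OC(C)(C)CCc4c3)c(O)cc2O1 | intermediate
15 | 1-(5,7-dihydroxy-2,2-dimethylchroman-6-yl)-3-(2,2-dimethylchroman-6-yl)propan-1-one (CNP0080574.0, achiral) | CC1(C)CCc2cc(CCC(=O)c3c(O)cc4c(c3O)CCC(C)(C)O4)ccc2O1 | target

Total step count: 6. Longest linear sequence: 6 (1 → 4 → 6 → 9 → 13 → 14 → 15).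

Steps most likely to fail

Step 4 (new method).
- Risk: ring closure may run through the enol oxygen and resist correction. The first acylation may start at the central carbon. Intermolecular acylation may outrun cyclisation. Adventitious HCl may add to the prenyl alkene.
- Fallback: it uses known chemistry, takes ring A from phloroglucinol instead of building it, sets out from 6 and comes back at 15.
- Hydrogenation of 6 (H2, Pd/C, MeOH) should give methyl 3-(2,2-dimethylchroman-6-yl)propanoate F1.
- Saponification (LiOH, THF/H2O) should give 3-(2,2-dimethylchroman-6-yl)propanoic acid F2.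
- Friedel–Crafts acylation of phloroglucinol with F2 in BF3·OEt2 at 80 °C should give 3-(2,2-dimethylchroman-6-yl)-1-(2,4,6-trihydroxyphenyl)propan-1-one F3.
- Acid-catalysed reaction of F3 with isoprene 2 (Amberlyst-15, THF/heptane, 65 °C) should C-prenylate the symmetric ring to 3-(2,2-dimethylchroman-6-yl)-1-[2,4,6-trihydroxy-3-(3-methylbut-2-enyl)phenyl]propan-1-one F4.
- F4 should close in the same flask on the 4'-oxygen to 15.

Step 5.
- Risk: the tertiary cation may be captured by the chelated 2'-hydroxyl (poor regioselectivity between the two flanking oxygens), and intermolecular Friedel–Crafts alkylation of the electron-rich ring may compete.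
- Fallback: it replaces cationic closure by oxidative cyclodehydrogenation, sets out from 13 and comes back at 15.
- DDQ (1.1 equiv, benzene, rt) abstracts the benzylic hydride of the prenyl group. This generates the ortho-quinone methide through the free 4'-hydroxyl, which ionises more readily.
- Oxa-6π electrocyclisation should then give (E)-1-(5,7-dihydroxy-2,2-dimethyl-2H-chromen-6-yl)-3-(2,2-dimethylchroman-6-yl)prop-2-en-1-one F5.
- The conditions of step 6 saturate the chromene and the enone together, and would also repair any dehydrogenation of the ring B chroman.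

Step 3.
- Risk: conjugate addition of the enolate to the cinnamate, migration of the enolate to the internal position, and self-aldolisation of the ketone.
- Fallback: it forms the C1=C2 alkene by condensation instead of the C3–C4 bond by acylation, sets out from 4 and comes back at 9.
- Bromine–lithium exchange on 4 (n-BuLi, THF, −78 °C) and a DMF quench should give 2,2-dimethylchroman-6-carbaldehyde F6.
- Separately, the dianion of acetylacetone (NaH, then n-BuLi, THF, 0 °C) is alkylated at its terminal carbon by prenyl bromide to give 8-methylnon-7-ene-2,4-dione F7.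
- Boron-templated aldol condensation of F6 with F7 (B2O3, B(OnBu)3, n-BuNH2, EtOAc, 80 °C; then dilute HCl) masks the central CH2 as a chelate. It should condense at the less hindered methyl terminus, as in curcuminoid and dehydrogingerdione preparations, to give 9.

Further compounds
F1 | step 4 | methyl 3-(2,2-dimethylchroman-6-yl)propanoate | COC(=O)CCc1ccc2OC(C)(C)CCc2c1
F2 | step 4 | 3-(2,2-dimethylchroman-6-yl)propanoic acid | OC(=O)CCc1ccc2OC(C)(C)CCc2c1
F3 | step 4 | 3-(2,2-dimethylchroman-6-yl)-1-(2,4,6-trihydroxyphenyl)propan-1-one | O=C(CCc1ccc2OC(C)(C)CCc2c1)c1c(O)cc(O)cc1O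
F4 | step 4 | 3-(2,2-dimethylchroman-6-yl)-1-[2,4,6-trihydroxy-3-(3-methylbut-2-enyl)phenyl]propan-1-one | CC(C)=CCc1c(O)cc(O)c(C(=O)CCc2ccc3OC(C)(C)CCc3c2)c1O
F5 | step 5 | (E)-1-(5,7-dihydroxy-2,2-dimethyl-2H-chromen-6-yl)-3-(2,2-dimethylchroman-6-yl)prop-2-en-1-one | CC1(C)C=Cc2c(O)c(C(=O)/C=C/c3ccc4OC(C)(C)CCc4c3)c(O)cc2O1
F6 | step 3 | 2,2-dimethylchroman-6-carbaldehyde | O=Cc1ccc2OC(C)(C)CCc2c1
F7 | step 3 | 8-methylnon-7-ene-2,4-dione | CC(=O)CC(=O)CCC=C(C)C
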